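## The problem

Theaflavin-3-gallate (40) is a 5H-benzo[7]annulen-5-one (benzotropolone) that carries two flavan-3-ol units through their C2 atoms: one on the benzo ring at C1, esterified at O3 with gallic acid, and one on the tropolone ring at C8 with a free 3-hydroxyl. The core is fully substituted (oxygen at C3, C4, C5 and C6, carbon at C1 and C8), so it must be built with two carbon handles that can be told apart. There are four stereocentres, C2 and C3 of each chroman, all R and 2,3-cis; within one chroman C3 and C2 can be set together by a stereospecific oxidation of a Z-alkene followed by ring closure with inversion, but the two chromans are separated by the flat core and cannot control each other, so each pair needs reagent control. The two flavan units differ only in the gallate, so their 3-hydroxyls have to appear at different times. The free compound has nine phenols and a tropolone hydroxyl that are easily oxidised, a base-labile ester and cis-flavan units that can epimerise at C2. The tropone carbonyl is basic and the ring accepts hydride and organometallic reagents, so late steps must be neutral or mildly acidic, free of hydride donors, and end with hydrogenolysis of benzyl ethers. The feature that opens the route is that C8 lies between the two CH carbons C7 and C9, C6 carries oxygen next to the C5 carbonyl, and C9 is benzylic to the benzo ring (para to the C3 oxygen through C9a). The seven-membered ring is therefore a 1,2-naphthoquinone 2-monoketal (C5, C6, C7, C9, C9a, C4a) into whose C7–C9 bond one carbene carbon, C8, is inserted.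

## Retrosynthesis

**Deprotection (40 ← 39 ← 38).** The ten O–benzyl bonds and the enolic O–methyl bond of the tropolone are cut last. Benzyl ethers are chosen throughout because hydrogenolysis is neutral and is the established last step for flavanol gallates. The methyl ether is what the key step delivers and is an enol ether that dilute acid hydrolyses. The forward steps must not reduce the tropolone ring or epimerise C2.

**Gallate (38 ← 36 + 37).** The ester C–O bond is cut. Acylation is placed after both chromans exist, so that the only free hydroxyl of 36 is the right one; the other 3-hydroxyl was capped as a benzyl ether in 31. This uses the order of events instead of an orthogonal protecting-group pair.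

**Flavan on the benzo ring (36 ← 34 ← 33 ← 32 + 25).** O1–C2 is cut (phenol opening of a cis-epoxide, 6-endo, inversion at C2), then both epoxide C–O bonds (Jacobsen epoxidation of a Z-alkene), then the alkene (Wittig reaction of aldehyde 32 with the ylide 26 from salt 25). The neighbouring cut, an E-alkene with asymmetric dihydroxylation, gives the 2,3-trans series and needs an oxidation and hydride reduction at C3, which the tropone would not tolerate. The Z-alkene/epoxide path gives cis directly and uses no hydride. The precursor 32 has one chroman less and no new stereocentres.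

**C1 handle (32 ← 31 ← 30).** The formyl carbon is cut from C1, back to the aryl bromide 31 (palladium-catalysed formylation). The bromide has been in place since the first step and is inert until then. Benzylation of 30 to 31 marks the C8 flavan hydroxyl.

**Flavan on the tropolone ring (30 ← 28 ← 27 ← 17 + 25).** The same three cuts as above, applied to the C8 aldehyde 17. This unit is built first, while the molecule is small, because its ring closure is the less certain one (C2 is attached to the electron-poor ring).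

**C8 handle (17 ← 15 ← 14).** The aldehyde is taken back to the ester of the key product through the acid 15 and its chloride 16. A tert-butyl ester is chosen so that the acid is freed by acidolysis, and the chloride is reduced by tin hydride and palladium. An ethyl ester would need hydroxide or an aluminium hydride, and both attack the methoxytropone.

**Key disconnection (14 ← 11 + 12, through 13).** C7–C8 and C8–C9 are cut, which removes C8 as a carbene carbon and contracts the tropolone to the 2,2-dimethoxynaphthalen-1(2H)-one 11. Against an oxidative catechol/pyrogallol coupling, this cut places the C8 carboxyl and the C1 bromide without any regiochemical question, and it is redox-neutral. The precursor is a bicyclic monoketal without stereocentres. The forward reaction must cyclopropanate one alkene in the presence of ketal oxygens and four arenes, and must open the fused cyclopropane bond.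

**Monoketal (11 ← 10 ← 8 ← 7).** The ketal is cut back to the 2-methoxy-1-naphthol 10 (PhI(OAc)2 in methanol). Direct ketalisation of quinone 8 is avoided because acidic methanol adds to C4 of 1,2-naphthoquinones. Compound 10 comes from 8 by reduction and methylation of the less hindered 2-hydroxyl, and 8 from naphthol 7 by ortho-oxygenation with IBX.

**Naphthol (7 ← 5 ← 2 + 3; 2 ← 1).** The C1–C8a bond of the naphthalene is cut (cyclisation of the arylbutenoic acid 5), then the alkene (Wittig reaction of 2 with 3). The bromine of 2 blocks the normally preferred ring position, so the oxygens end at C7 and C8, and it later serves as the C1 handle of the core.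

**Ring A fragment (25 ← 24 ← 23 ← 21 ← 20 ← 19 ← 18).** The C–P and C–I bonds, the hydroboration, the methylenation and the two protections lead back to 2,4,6-trihydroxybenzaldehyde 18. One salt, 25, serves both flavan units, and its silyl ether is orthogonal to all benzyl ethers.

## Roads not taken

Alternative 1: This cuts the four C–O bonds of two oxiranes in the bis(cis-epoxide) A1 and goes back to the bis-(Z)-1,3-diarylpropene A2 on a finished benzotropolone. In the forward step (salen)MnCl (a trivalent manganese complex) with m-CPBA and N-methylmorpholine N-oxide epoxidises both Z-alkenes with the same facial sense, so one operation sets all four stereocentres; two phenol closures then invert C2 and C2′.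
- Merits: the highest stereochemical economy of all the plans; a statistical gain in enantiopurity, because a wrong-face event at either alkene ends in a separable diastereomer; and about three steps fewer after the core than the chosen plan (one epoxidation, no benzylation of a chroman hydroxyl, no late formylation).
- Weak points: it does not say where a benzotropolone with two alkenyl arms comes from. The two alkenes are electronically different, one conjugated with the catechol ring and one with the tropolone, yet must respond to one set of conditions. The two 3-hydroxyls can only be told apart by two different ring A protecting groups (silyl and methoxymethyl in A1), so two ring A fragments are needed, and the acetal must be removed by acid while an epoxide, a gallate and a finished chroman are present.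
- Comparison: the chosen plan uses the same epoxidation and closure, but twice in sequence (27 to 30, 33 to 36). It pays with a longer linear sequence. It gains a core that arrives from step 7 with both handles in place, a single ring A fragment 25, separate tuning of each epoxidation, and differentiation of the hydroxyls by order of events.

Alternative 2: This cuts O1–C2 and C3–C4 in both pyran rings, so that each ring A arrives as the o-quinone methide A4 and the core as the bis(silyl enol ether) A5. In the forward step N-benzylcinchoninium or N-benzylcinchonidinium fluoride (whichever pseudoenantiomer delivers the 3R,3′R adduct) unmasks both partners, each enolate adds to a methide carbon and each phenoxide closes on a ketone, giving the bis(2-hydroxychroman) hemiketal A3 with C3 and C3′ set. C2 and C2′ would be set later by reductive removal of the anomeric hydroxyls.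
- Merits: the most convergent construction of the pyran rings, a trivial ring A component, and the gallate in place from the start. On paper it is much shorter than the chosen plan.
- Weak points: two independent Michael additions of α-oxygenated enolates must both be face-selective under ion-pair control on a large substrate, which has no close precedent. The acyloxy enolate can transfer or eliminate its gallate. Two hemiketals must then be reduced to the 2,3-cis series with silane and Lewis acid on a tropolone. A5 still needs a benzotropolone functionalised at C1 and C8.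
- Comparison: Alternative 2 is better in step count. The chosen plan sets each stereocentre by a reaction class with an established facial model and leaves C2 to a stereospecific closure.

Alternative 3: This cuts the two C(sp2)–C(sp3) bonds C8–C2′ and C1–C2, giving the dihalide A7 and the two cis-chroman-2-yl stannanes A8 and A9. In the forward step Pd2(dba)3, a bulky biarylphosphine (JackiePhos), CuCl and KF couple first the iodide with A8 and then the bromide with A9, each with retention, to give A6, which is one hydrogenolysis away from the target.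
- Merits: the highest convergence, all stereocentres made on small fragments, no oxidation on the tropolone, halogen order as site control, and a one-step endgame.
- Weak points: the cis-2-stannylchroman-3-ol derivatives are not known compounds, and making them enantiopure and cis is a problem as large as a flavan synthesis. After transmetalation the carbon–metal bond has a β-oxygen leaving group (a gallate in A9), which invites elimination to a 4H-chromene. A secondary α-oxy stannane must couple at the peri-hindered C1 bromide.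
- Comparison: if the stannanes were available, Alternative 3 would be clearly better in convergence and endgame. The chosen plan gives up convergence for steps that all belong to known reaction classes. Its key step delivers a core of the A7 type (bromide at C1, carboxyl at C8), so it would not block a later move to this road.

Key step: step 7

Remark: cyclopropane 13 is expected as a mixture of racemic exo and endo isomers; all three of its stereocentres disappear in the ring enlargement, so it is drawn without configuration.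

## Route

Step 1
Reactants: 1 3,4-bis(benzyloxy)benzaldehyde
Product: 2 2-bromo-4,5-bis(benzyloxy)benzaldehyde
Conditions: Br2, NaOAc, AcOH, rt
Reagents that add atoms: bromine, BrBr
Why: Electrophilic aromatic bromination; the position para to the 3-benzyloxy group (ortho to the formyl group) is the most activated unhindered site, as in the bromination of veratraldehyde. Acetate buffers HBr so that the benzyl ethers survive.

Step 2
Reactants: 2 2-bromo-4,5-bis(benzyloxy)benzaldehyde; 3 (2-carboxyethyl)triphenylphosphonium bromide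
Product: 5 (E)-4-[2-bromo-4,5-bis(benzyloxy)phenyl]but-3-enoic acid, via carboxylate ylide 4 (not isolated)
Conditions: NaN(SiMe3)2 (2.2 equiv), THF, 0 °C → rt; then aq. HCl
Reagents that add atoms: none
Why: Wittig olefination with the carboxylate-bearing ylide gives the β,γ-unsaturated acid directly, mainly as the E isomer. The alkene geometry is not critical because it equilibrates through the dienolate in the next step.

Step 3
Reactants: 5 (E)-4-[2-bromo-4,5-bis(benzyloxy)phenyl]but-3-enoic acid
Product: 7 5-bromo-7,8-bis(benzyloxy)naphthalen-1-ol, via naphthyl acetate 6 (not isolated)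
Conditions: Ac2O, NaOAc, 140 °C; then K2CO3, MeOH, rt
Reagents that add atoms: none
Why: Classical cyclisation of a 4-arylbut-3-enoic acid through its mixed anhydride (dienylketene, 6π-electrocyclisation, enol acetylation). Bromine blocks one ortho position, so closure must occur next to the benzyloxy group and gives the 7,8-dioxygenated naphthalene; the conditions are not acidic, so the benzyl ethers survive.

Step 4
Reactants: 7 5-bromo-7,8-bis(benzyloxy)naphthalen-1-ol
Product: 8 5-bromo-7,8-bis(benzyloxy)naphthalene-1,2-dione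
Conditions: IBX, DMF, rt
Reagents that add atoms: 2-iodoxybenzoic acid (IBX), O=C1OI(=O)(O)c2ccccc12
Why: IBX oxygenates phenols at a free ortho position by intramolecular oxygen transfer from the aryloxy–iodine intermediate and gives o-quinones. C2 is the only free ortho position of 7.

Step 5
Reactants: 8 5-bromo-7,8-bis(benzyloxy)naphthalene-1,2-dione
Product: 10 5-bromo-7,8-bis(benzyloxy)-2-methoxynaphthalen-1-ol, via naphthalene-1,2-diol 9 (not isolated)
Conditions: Na2S2O4, THF/H2O, rt; then K2CO3 (1.1 equiv), MeI (1.05 equiv), acetone, rt, under argon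
Reagents that add atoms: iodomethane, CI
Why: Dithionite reduces the quinone to the catechol, which is methylated at once under mild Williamson conditions. O1 is flanked by the peri benzyloxy group at C8 and hydrogen-bonded to it, so the less hindered 2-hydroxyl should react first.

Step 6
Reactants: 10 5-bromo-7,8-bis(benzyloxy)-2-methoxynaphthalen-1-ol
Product: 11 5-bromo-7,8-bis(benzyloxy)-2,2-dimethoxynaphthalen-1(2H)-one
Conditions: PhI(OAc)2, MeOH, 0 °C
Reagents that add atoms: methanol, CO
Why: Oxidative dearomatisation of a 2-methoxy-1-naphthol with a trivalent iodine reagent in methanol (masked o-quinone formation). Methanol adds to the carbon that already carries the methoxy group; in the naphthalene series such monoketals do not dimerise.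

Step 7
Reactants: 11 5-bromo-7,8-bis(benzyloxy)-2,2-dimethoxynaphthalen-1(2H)-one; 12 tert-butyl diazoacetate
Product: 14 tert-butyl 1-bromo-3,4-bis(benzyloxy)-6-methoxy-5-oxo-5H-benzo[7]annulene-8-carboxylate, via cyclopropane ester 13 (not isolated)
Conditions: Rh2(OAc)4 (1 mol%), 12 (slow addition), CH2Cl2, rt; then anhydrous camphorsulfonic acid (0.2 equiv), same flask, 0 °C → rt
Reagents that add atoms: none
Why: The electrophilic rhodium carbenoid formed from 12 with loss of N2 adds in a concerted, asynchronous [2+1] fashion to the cis-disubstituted C3=C4 alkene of 11 (naphthalenone numbering), which is conjugated with the dialkoxyarene; this forms C7–C8 and C8–C9 (product numbering) and closes the three-membered ring of 13. Camphorsulfonic acid then ionises the ketal at C6 to an oxocarbenium ion that is a cyclopropylcarbinyl cation; the ring-fusion bond C7–C9 breaks, the charge moves to benzylic C9, and loss of the C8 proton gives the aromatic tropolone ether 14 without any change of oxidation level. The closest known reactions are the Rh2(OAc)4-catalysed cyclopropanation of cyclic styrenes (indene, 1,2-dihydronaphthalene, chromenes) with diazoacetates and the acid-promoted enlargement of cyclopropane-fused o-quinone monoketals to tropolone ethers. The seven-membered ring is therefore not closed end to end; it arises by one-carbon enlargement of the six-membered ring through cleavage of the shared bond (cyclopropylcarbinyl to homoallyl rearrangement). No stereocentre survives: the three stereocentres of 13 are erased on aromatisation, so the exo/endo ratio does not matter. The step needs chemoselectivity for the alkene over the ketal oxygens (ylide formation), the ketone and the arene rings; the alkene is the most electron-rich unhindered π-bond, the ketal oxygens are hindered and deactivated by the adjacent carbonyl, and slow addition of 12 suppresses carbene dimerisation. It also needs the fused bond, not the C7–C8 bond, to break; only that cleavage gives a cation stabilised by the arene and its para benzyloxy group at C3, whereas the other would place the charge next to the ester. The acid is catalytic and anhydrous so that the enolic methyl ether and the tert-butyl ester survive.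

Step 8
Reactants: 14 tert-butyl 1-bromo-3,4-bis(benzyloxy)-6-methoxy-5-oxo-5H-benzo[7]annulene-8-carboxylate
Product: 15 1-bromo-3,4-bis(benzyloxy)-6-methoxy-5-oxo-5H-benzo[7]annulene-8-carboxylic acid
Conditions: CF3CO2H/CH2Cl2 (1:4), 0 °C → rt
Reagents that add atoms: none
Why: Acidolysis of the tert-butyl ester (loss of 2-methylpropene) under anhydrous conditions leaves the aryl benzyl ethers and the enolic methyl ether untouched. It frees the acid without hydroxide or hydride, both of which attack the methoxytropone.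

Step 9
Reactants: 15 1-bromo-3,4-bis(benzyloxy)-6-methoxy-5-oxo-5H-benzo[7]annulene-8-carboxylic acid
Product: 17 1-bromo-3,4-bis(benzyloxy)-6-methoxy-5-oxo-5H-benzo[7]annulene-8-carbaldehyde, via acid chloride 16 (not isolated)
Conditions: 1-chloro-N,N,2-trimethylprop-1-en-1-amine (1.05 equiv), CH2Cl2, 0 °C; then Bu3SnH, Pd(PPh3)4 (3 mol%), toluene, rt
Reagents that add atoms: none
Why: The α-chloroenamine converts the acid into its chloride under neutral conditions, and palladium-catalysed hydrostannolysis of acyl chlorides gives aldehydes. Oxidative addition of zerovalent palladium to the C(O)–Cl bond is much faster at room temperature than to the hindered, electron-rich aryl bromide.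

Step 10
Reactants: 18 2,4,6-trihydroxybenzaldehyde
Product: 19 2,4-bis(benzyloxy)-6-hydroxybenzaldehyde
Conditions: BnBr (2.1 equiv), K2CO3, DMF, rt
Reagents that add atoms: benzyl bromide, BrCc1ccccc1
Why: Williamson etherification; the 4-hydroxyl and one ortho hydroxyl are alkylated, while the remaining ortho hydroxyl, hydrogen-bonded to the formyl group, is the least nucleophilic and stays free, as known for 2,4,6-trihydroxyaryl carbonyl compounds.

Step 11
Reactants: 19 2,4-bis(benzyloxy)-6-hydroxybenzaldehyde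
Product: 20 2,4-bis(benzyloxy)-6-[(triisopropylsilyl)oxy]benzaldehyde
Conditions: iPr3SiOTf, 2,6-lutidine, CH2Cl2, 0 °C
Reagents that add atoms: triisopropylsilyl triflate, CC(C)[Si](OS(=O)(=O)C(F)(F)F)(C(C)C)C(C)C
Why: Silylation of the chelated phenol with the reactive silyl triflate. The triisopropylsilyl aryl ether withstands ylides, boranes and mild base and is removed later by fluoride.

Step 12
Reactants: 20 2,4-bis(benzyloxy)-6-[(triisopropylsilyl)oxy]benzaldehyde
Product: 21 1,5-bis(benzyloxy)-2-ethenyl-3-[(triisopropylsilyl)oxy]benzene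
Conditions: Ph3PCH3Br, KN(SiMe3)2, THF, 0 °C → rt
Reagents that add atoms: methyltriphenylphosphonium bromide, C[P+](c1ccccc1)(c1ccccc1)c1ccccc1.[Br-]
Why: Wittig methylenation; the small ylide reaches the doubly ortho-substituted aldehyde.

Step 13
Reactants: 21 1,5-bis(benzyloxy)-2-ethenyl-3-[(triisopropylsilyl)oxy]benzene
Product: 23 2-{2,4-bis(benzyloxy)-6-[(triisopropylsilyl)oxy]phenyl}ethanol, via alkylborane 22 (not isolated)
Conditions: 9-BBN, THF, rt; then H2O2, aq. NaOAc, 0 °C → rt
Reagents that add atoms: hydrogen peroxide, OO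
Why: Anti-Markovnikov hydroboration of the styrene with the bulky borane, then oxidation of the carbon–boron bond with retention. The buffered peroxide spares the aryl silyl ether.

Step 14
Reactants: 23 2-{2,4-bis(benzyloxy)-6-[(triisopropylsilyl)oxy]phenyl}ethanol
Product: 24 1,5-bis(benzyloxy)-2-(2-iodoethyl)-3-[(triisopropylsilyl)oxy]benzene
Conditions: I2, PPh3, imidazole, CH2Cl2, 0 °C → rt
Reagents that add atoms: iodine, II
Why: Appel-type conversion of the primary alcohol into the iodide through the alkoxyphosphonium salt (SN2).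

Step 15
Reactants: 24 1,5-bis(benzyloxy)-2-(2-iodoethyl)-3-[(triisopropylsilyl)oxy]benzene
Product: 25 (2-{2,4-bis(benzyloxy)-6-[(triisopropylsilyl)oxy]phenyl}ethyl)triphenylphosphonium iodide
Conditions: PPh3, MeCN, 80 °C
Reagents that add atoms: triphenylphosphine, c1ccc(cc1)P(c1ccccc1)c1ccccc1
Why: Quaternisation of the phosphine by the primary iodide (SN2). The salt is the ring A fragment for both flavan units (steps 16 and 21).

Step 16
Reactants: 17 1-bromo-3,4-bis(benzyloxy)-6-methoxy-5-oxo-5H-benzo[7]annulene-8-carbaldehyde; 25 (2-{2,4-bis(benzyloxy)-6-[(triisopropylsilyl)oxy]phenyl}ethyl)triphenylphosphonium iodide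
Product: 27 1-bromo-3,4-bis(benzyloxy)-8-[(1Z)-3-{2,4-bis(benzyloxy)-6-[(triisopropylsilyl)oxy]phenyl}prop-1-en-1-yl]-6-methoxy-5H-benzo[7]annulen-5-one, via phosphonium ylide 26 (not isolated)
Conditions: 25, NaN(SiMe3)2, THF, −78 → 0 °C; then 17, −78 °C → rt
Reagents that add atoms: none
Why: Wittig reaction of the non-stabilised, lithium-free ylide proceeds under kinetic control through the cis-oxaphosphetane and gives the Z-alkene. At −78 °C the aldehyde reacts far faster than the methoxytropone ring.

Step 17
Reactants: 27 1-bromo-3,4-bis(benzyloxy)-8-[(1Z)-3-{2,4-bis(benzyloxy)-6-[(triisopropylsilyl)oxy]phenyl}prop-1-en-1-yl]-6-methoxy-5H-benzo[7]annulen-5-one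
Product: 28 1-bromo-3,4-bis(benzyloxy)-8-[(2S,3R)-3-{2,4-bis(benzyloxy)-6-[(triisopropylsilyl)oxy]benzyl}oxiran-2-yl]-6-methoxy-5H-benzo[7]annulen-5-one
Conditions: (S,S)-(salen)MnCl [(S,S)-N,N′-bis(3,5-di-tert-butylsalicylidene)-1,2-cyclohexanediaminomanganese chloride] (5 mol%), m-CPBA, N-methylmorpholine N-oxide, CH2Cl2, −78 °C
Reagents that add atoms: m-chloroperbenzoic acid, OOC(=O)c1cccc(Cl)c1
Why: Jacobsen epoxidation; conjugated cis-disubstituted alkenes are the best substrates of (salen)MnCl catalysts. By analogy with indene and cis-β-methylstyrene the (S,S)-catalyst should deliver oxygen to the face that gives the (2S,3R)-cis-epoxide, which sets C3 as in the target and C2 for inversion. The low-temperature peracid conditions limit leakage to the trans-epoxide and avoid hypochlorite, which could chlorinate ring A.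

Step 18
Reactants: 28 1-bromo-3,4-bis(benzyloxy)-8-[(2S,3R)-3-{2,4-bis(benzyloxy)-6-[(triisopropylsilyl)oxy]benzyl}oxiran-2-yl]-6-methoxy-5H-benzo[7]annulen-5-one
Product: 30 1-bromo-3,4-bis(benzyloxy)-8-[(2R,3R)-5,7-bis(benzyloxy)-3-hydroxychroman-2-yl]-6-methoxy-5H-benzo[7]annulen-5-one, via epoxy phenol 29 (not isolated)
Conditions: Bu4NF, AcOH, THF, 0 °C; then camphorsulfonic acid (cat.), CH2Cl2, 0 °C
Reagents that add atoms: none
Why: Buffered fluoride frees the phenol without base-induced 5-exo opening. Acid catalysis then gives anti 6-endo opening of the epoxide at C2, whose developing positive charge is delocalised into the C8=C9 bond of the core; this inverts C2 (S to R), leaves C3 untouched and gives the 2,3-cis-flavan-3-ol, as in the known epoxide route to flavan-3-ols from 2-(3-aryloxiranylmethyl)phenols.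

Step 19
Reactants: 30 1-bromo-3,4-bis(benzyloxy)-8-[(2R,3R)-5,7-bis(benzyloxy)-3-hydroxychroman-2-yl]-6-methoxy-5H-benzo[7]annulen-5-one
Product: 31 1-bromo-3,4-bis(benzyloxy)-6-methoxy-8-[(2R,3R)-3,5,7-tris(benzyloxy)chroman-2-yl]-5H-benzo[7]annulen-5-one
Conditions: 2-benzyloxy-1-methylpyridinium triflate, MgO, PhCF3, 85 °C
Reagents that add atoms: 2-benzyloxy-1-methylpyridinium triflate, C[n+]1ccccc1OCc1ccccc1.[O-]S(=O)(=O)C(F)(F)F
Why: Benzyl transfer from the pyridinium salt under neutral conditions etherifies the secondary alcohol without the strong base that could epimerise C2. The benzyl ether marks this hydroxyl as the one not to be galloylated and falls in the final hydrogenolysis.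

Step 20
Reactants: 31 1-bromo-3,4-bis(benzyloxy)-6-methoxy-8-[(2R,3R)-3,5,7-tris(benzyloxy)chroman-2-yl]-5H-benzo[7]annulen-5-one
Product: 32 3,4-bis(benzyloxy)-6-methoxy-5-oxo-8-[(2R,3R)-3,5,7-tris(benzyloxy)chroman-2-yl]-5H-benzo[7]annulene-1-carbaldehyde
Conditions: Pd(OAc)2 (2 mol%), di(1-adamantyl)-n-butylphosphine (6 mol%), TMEDA, CO/H2 (1:1, 5 bar), toluene, 100 °C
Reagents that add atoms: carbon monoxide, [C-]#[O+]
Why: Palladium-catalysed reductive carbonylation (formylation) of an aryl bromide with synthesis gas and a bulky dialkylphosphine. It tolerates electron-rich and ortho-substituted bromides, ethers and ketones and avoids aryllithium or Grignard intermediates, which the tropone would not survive.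

Step 21
Reactants: 32 3,4-bis(benzyloxy)-6-methoxy-5-oxo-8-[(2R,3R)-3,5,7-tris(benzyloxy)chroman-2-yl]-5H-benzo[7]annulene-1-carbaldehyde; 25 (2-{2,4-bis(benzyloxy)-6-[(triisopropylsilyl)oxy]phenyl}ethyl)triphenylphosphonium iodide
Product: 33 3,4-bis(benzyloxy)-1-[(1Z)-3-{2,4-bis(benzyloxy)-6-[(triisopropylsilyl)oxy]phenyl}prop-1-en-1-yl]-6-methoxy-8-[(2R,3R)-3,5,7-tris(benzyloxy)chroman-2-yl]-5H-benzo[7]annulen-5-one
Conditions: 25, NaN(SiMe3)2, THF, −78 → 0 °C; then 32, −78 °C → rt
Reagents that add atoms: none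
Why: The same Z-selective Wittig reaction as in step 16, now on the aryl aldehyde at C1; deprotonation of 25 regenerates the phosphorane 26 described there, which is used at once. The preformed ylide is consumed by the aldehyde at low temperature, so the existing chroman is not exposed to free base.

Step 22
Reactants: 33 3,4-bis(benzyloxy)-1-[(1Z)-3-{2,4-bis(benzyloxy)-6-[(triisopropylsilyl)oxy]phenyl}prop-1-en-1-yl]-6-methoxy-8-[(2R,3R)-3,5,7-tris(benzyloxy)chroman-2-yl]-5H-benzo[7]annulen-5-one
Product: 34 3,4-bis(benzyloxy)-1-[(2S,3R)-3-{2,4-bis(benzyloxy)-6-[(triisopropylsilyl)oxy]benzyl}oxiran-2-yl]-6-methoxy-8-[(2R,3R)-3,5,7-tris(benzyloxy)chroman-2-yl]-5H-benzo[7]annulen-5-one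
Conditions: (S,S)-(salen)MnCl (5 mol%), m-CPBA, N-methylmorpholine N-oxide, CH2Cl2, −78 °C
Reagents that add atoms: m-chloroperbenzoic acid, OOC(=O)c1cccc(Cl)c1
Why: The same Jacobsen epoxidation; this alkene is conjugated with the electron-rich dialkoxyarene and is a typical substrate. The catalyst, not the distant C8 flavan, controls the face, so the (S,S)-catalyst again gives the (2S,3R)-cis-epoxide.

Step 23
Reactants: 34 3,4-bis(benzyloxy)-1-[(2S,3R)-3-{2,4-bis(benzyloxy)-6-[(triisopropylsilyl)oxy]benzyl}oxiran-2-yl]-6-methoxy-8-[(2R,3R)-3,5,7-tris(benzyloxy)chroman-2-yl]-5H-benzo[7]annulen-5-one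
Product: 36 3,4-bis(benzyloxy)-1-[(2R,3R)-5,7-bis(benzyloxy)-3-hydroxychroman-2-yl]-6-methoxy-8-[(2R,3R)-3,5,7-tris(benzyloxy)chroman-2-yl]-5H-benzo[7]annulen-5-one, via epoxy phenol 35 (not isolated)
Conditions: Bu4NF, AcOH, THF, 0 °C; then camphorsulfonic acid (cat.), CH2Cl2, −20 °C
Reagents that add atoms: none
Why: The same desilylation and acid-catalysed 6-endo closure. C2 is here a p-alkoxybenzylic carbon as in the classical flavan syntheses; attack occurs there with inversion and gives the second (2R,3R)-cis-flavan-3-ol, whose hydroxyl is the only free one in the molecule.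

Step 24
Reactants: 36 3,4-bis(benzyloxy)-1-[(2R,3R)-5,7-bis(benzyloxy)-3-hydroxychroman-2-yl]-6-methoxy-8-[(2R,3R)-3,5,7-tris(benzyloxy)chroman-2-yl]-5H-benzo[7]annulen-5-one; 37 3,4,5-tris(benzyloxy)benzoic acid
Product: 38 (2R,3R)-5,7-bis(benzyloxy)-2-{3,4-bis(benzyloxy)-6-methoxy-5-oxo-8-[(2R,3R)-3,5,7-tris(benzyloxy)chroman-2-yl]-5H-benzo[7]annulen-1-yl}chroman-3-yl 3,4,5-tris(benzyloxy)benzoate
Conditions: 37, EDC·HCl, DMAP, CH2Cl2, rt
Reagents that add atoms: none
Why: Carbodiimide/DMAP (Steglich) esterification, the standard way to 3-O-gallates of benzylated epi-flavanols. Only one hydroxyl is free, so no selectivity is needed, and C3 is not touched.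

Step 25
Reactants: 38 (2R,3R)-5,7-bis(benzyloxy)-2-{3,4-bis(benzyloxy)-6-methoxy-5-oxo-8-[(2R,3R)-3,5,7-tris(benzyloxy)chroman-2-yl]-5H-benzo[7]annulen-1-yl}chroman-3-yl 3,4,5-tris(benzyloxy)benzoate
Product: 39 (2R,3R)-5,7-bis(benzyloxy)-2-{3,4-bis(benzyloxy)-6-hydroxy-5-oxo-8-[(2R,3R)-3,5,7-tris(benzyloxy)chroman-2-yl]-5H-benzo[7]annulen-1-yl}chroman-3-yl 3,4,5-tris(benzyloxy)benzoate
Conditions: 2 M aq. HCl, THF, 40 °C
Reagents that add atoms: water, O
Why: The tropolone methyl ether is the enol ether of a 1,2-diketone (a vinylogous ester) and is hydrolysed by dilute aqueous acid. Benzyl ethers, the gallate and the chroman rings are stable to these conditions.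

Step 26
Reactants: 39 (2R,3R)-5,7-bis(benzyloxy)-2-{3,4-bis(benzyloxy)-6-hydroxy-5-oxo-8-[(2R,3R)-3,5,7-tris(benzyloxy)chroman-2-yl]-5H-benzo[7]annulen-1-yl}chroman-3-yl 3,4,5-tris(benzyloxy)benzoate
Product: 40 theaflavin-3-gallate
Conditions: H2 (1 atm), Pd(OH)2/C, THF/MeOH, rt
Reagents that add atoms: none
Why: Hydrogenolysis of the nine aryl benzyl ethers and the one alkyl benzyl ether, the standard last step for benzylated flavanol gallates. The conditions are neutral, so C2 is not epimerised and the ester is not cleaved.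

## Compound list

1 | 3,4-bis(benzyloxy)benzaldehyde | O=Cc1ccc(OCc2ccccc2)c(OCc2ccccc2)c1 | starting material
2 | 2-bromo-4,5-bis(benzyloxy)benzaldehyde | O=Cc1cc(OCc2ccccc2)c(OCc2ccccc2)cc1Br | intermediate
3 | (2-carboxyethyl)triphenylphosphonium bromide | OC(=O)CC[P+](c1ccccc1)(c1ccccc1)c1ccccc1.[Br-] | starting material
4 | sodium 3-(triphenylphosphoranylidene)propanoate (not isolated) | [Na+].[O-]C(=O)CC=P(c1ccccc1)(c1ccccc1)c1ccccc1 | intermediate
5 | (E)-4-[2-bromo-4,5-bis(benzyloxy)phenyl]but-3-enoic acid | OC(=O)C/C=C/c1cc(OCc2ccccc2)c(OCc2ccccc2)cc1Br | intermediate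
6 | 5-bromo-7,8-bis(benzyloxy)naphthalen-1-yl acetate (not isolated) | CC(=O)Oc1cccc2c(Br)cc(OCc3ccccc3)c(OCc3ccccc3)c12 | intermediate
7 | 5-bromo-7,8-bis(benzyloxy)naphthalen-1-ol | Oc1cccc2c(Br)cc(OCc3ccccc3)c(OCc3ccccc3)c12 | intermediate
8 | 5-bromo-7,8-bis(benzyloxy)naphthalene-1,2-dione | O=C1C=Cc2c(Br)cc(OCc3ccccc3)c(OCc3ccccc3)c2C1=O | intermediate
9 | 5-bromo-7,8-bis(benzyloxy)naphthalene-1,2-diol (not isolated) | Oc1ccc2c(Br)cc(OCc3ccccc3)c(OCc3ccccc3)c2c1O | intermediate
10 | 5-bromo-7,8-bis(benzyloxy)-2-methoxynaphthalen-1-ol | COc1ccc2c(Br)cc(OCc3ccccc3)c(OCc3ccccc3)c2c1O | intermediate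
11 | 5-bromo-7,8-bis(benzyloxy)-2,2-dimethoxynaphthalen-1(2H)-one | COC1(OC)C=Cc2c(Br)cc(OCc5ccccc5)c(OCc5ccccc5)c2C1=O | intermediate
12 | tert-butyl diazoacetate | CC(C)(C)OC(=O)C=[N+]=[N-] | starting material
13 | tert-butyl 7-bromo-4,5-bis(benzyloxy)-2,2-dimethoxy-3-oxo-1a,2,3,7b-tetrahydro-1H-cyclopropa[a]naphthalene-1-carboxylate (racemic exo/endo mixture, not isolated) | COC1(OC)C2C(C(=O)OC(C)(C)C)C2c2c(Br)cc(OCc5ccccc5)c(OCc5ccccc5)c2C1=O | intermediate
14 | tert-butyl 1-bromo-3,4-bis(benzyloxy)-6-methoxy-5-oxo-5H-benzo[7]annulene-8-carboxylate | Brc1cc(OCc5ccccc5)c(OCc5ccccc5)c2c(=O)c(OC)cc(C(=O)OC(C)(C)C)cc12 | intermediate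
15 | 1-bromo-3,4-bis(benzyloxy)-6-methoxy-5-oxo-5H-benzo[7]annulene-8-carboxylic acid | Brc1cc(OCc5ccccc5)c(OCc5ccccc5)c2c(=O)c(OC)cc(C(=O)O)cc12 | intermediate
16 | 1-bromo-3,4-bis(benzyloxy)-6-methoxy-5-oxo-5H-benzo[7]annulene-8-carbonyl chloride (not isolated) | Brc1cc(OCc5ccccc5)c(OCc5ccccc5)c2c(=O)c(OC)cc(C(=O)Cl)cc12 | intermediate
17 | 1-bromo-3,4-bis(benzyloxy)-6-methoxy-5-oxo-5H-benzo[7]annulene-8-carbaldehyde | Brc1cc(OCc5ccccc5)c(OCc5ccccc5)c2c(=O)c(OC)cc(C=O)cc12 | intermediate
18 | 2,4,6-trihydroxybenzaldehyde | O=Cc1c(O)cc(O)cc1O | starting material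
19 | 2,4-bis(benzyloxy)-6-hydroxybenzaldehyde | O=Cc1c(O)cc(OCc2ccccc2)cc1OCc1ccccc1 | intermediate
20 | 2,4-bis(benzyloxy)-6-[(triisopropylsilyl)oxy]benzaldehyde | O=Cc1c(O[Si](C(C)C)(C(C)C)C(C)C)cc(OCc2ccccc2)cc1OCc1ccccc1 | intermediate
21 | 1,5-bis(benzyloxy)-2-ethenyl-3-[(triisopropylsilyl)oxy]benzene | C=Cc1c(O[Si](C(C)C)(C(C)C)C(C)C)cc(OCc2ccccc2)cc1OCc1ccccc1 | intermediate
22 | 9-(2-{2,4-bis(benzyloxy)-6-[(triisopropylsilyl)oxy]phenyl}ethyl)-9-borabicyclo[3.3.1]nonane (not isolated) | CC(C)[Si](C(C)C)(C(C)C)Oc1cc(OCc2ccccc2)cc(OCc2ccccc2)c1CCB1C2CCCC1CCC2 | intermediate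
23 | 2-{2,4-bis(benzyloxy)-6-[(triisopropylsilyl)oxy]phenyl}ethanol | OCCc1c(O[Si](C(C)C)(C(C)C)C(C)C)cc(OCc2ccccc2)cc1OCc1ccccc1 | intermediate
24 | 1,5-bis(benzyloxy)-2-(2-iodoethyl)-3-[(triisopropylsilyl)oxy]benzene | ICCc1c(O[Si](C(C)C)(C(C)C)C(C)C)cc(OCc2ccccc2)cc1OCc1ccccc1 | intermediate
25 | (2-{2,4-bis(benzyloxy)-6-[(triisopropylsilyl)oxy]phenyl}ethyl)triphenylphosphonium iodide | [I-].CC(C)[Si](C(C)C)(C(C)C)Oc1cc(OCc2ccccc2)cc(OCc2ccccc2)c1CC[P+](c1ccccc1)(c1ccccc1)c1ccccc1 | intermediate
26 | (2-{2,4-bis(benzyloxy)-6-[(triisopropylsilyl)oxy]phenyl}ethylidene)triphenylphosphorane (not isolated) | CC(C)[Si](C(C)C)(C(C)C)Oc1cc(OCc2ccccc2)cc(OCc2ccccc2)c1CC=P(c1ccccc1)(c1ccccc1)c1ccccc1 | intermediate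
27 | 1-bromo-3,4-bis(benzyloxy)-8-[(1Z)-3-{2,4-bis(benzyloxy)-6-[(triisopropylsilyl)oxy]phenyl}prop-1-en-1-yl]-6-methoxy-5H-benzo[7]annulen-5-one | Brc1cc(OCc5ccccc5)c(OCc5ccccc5)c2c(=O)c(OC)cc(/C=C\Cc3c(O[Si](C(C)C)(C(C)C)C(C)C)cc(OCc5ccccc5)cc3OCc5ccccc5)cc12 | intermediate
28 | 1-bromo-3,4-bis(benzyloxy)-8-[(2S,3R)-3-{2,4-bis(benzyloxy)-6-[(triisopropylsilyl)oxy]benzyl}oxiran-2-yl]-6-methoxy-5H-benzo[7]annulen-5-one | Brc1cc(OCc5ccccc5)c(OCc5ccccc5)c2c(=O)c(OC)cc([C@@H]4O[C@@H]4Cc3c(O[Si](C(C)C)(C(C)C)C(C)C)cc(OCc5ccccc5)cc3OCc5ccccc5)cc12 | intermediate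
29 | 1-bromo-3,4-bis(benzyloxy)-8-{(2S,3R)-3-[2,4-bis(benzyloxy)-6-hydroxybenzyl]oxiran-2-yl}-6-methoxy-5H-benzo[7]annulen-5-one (not isolated) | Brc1cc(OCc5ccccc5)c(OCc5ccccc5)c2c(=O)c(OC)cc([C@@H]4O[C@@H]4Cc3c(O)cc(OCc5ccccc5)cc3OCc5ccccc5)cc12 | intermediate
30 | 1-bromo-3,4-bis(benzyloxy)-8-[(2R,3R)-5,7-bis(benzyloxy)-3-hydroxychroman-2-yl]-6-methoxy-5H-benzo[7]annulen-5-one | Brc1cc(OCc5ccccc5)c(OCc5ccccc5)c2c(=O)c(OC)cc([C@H]3Oc4cc(OCc5ccccc5)cc(OCc5ccccc5)c4C[C@H]3O)cc12 | intermediate
31 | 1-bromo-3,4-bis(benzyloxy)-6-methoxy-8-[(2R,3R)-3,5,7-tris(benzyloxy)chroman-2-yl]-5H-benzo[7]annulen-5-one | Brc1cc(OCc5ccccc5)c(OCc5ccccc5)c2c(=O)c(OC)cc([C@H]3Oc4cc(OCc5ccccc5)cc(OCc5ccccc5)c4C[C@H]3OCc5ccccc5)cc12 | intermediate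
32 | 3,4-bis(benzyloxy)-6-methoxy-5-oxo-8-[(2R,3R)-3,5,7-tris(benzyloxy)chroman-2-yl]-5H-benzo[7]annulene-1-carbaldehyde | O=Cc1cc(OCc5ccccc5)c(OCc5ccccc5)c2c(=O)c(OC)cc([C@H]3Oc4cc(OCc5ccccc5)cc(OCc5ccccc5)c4C[C@H]3OCc5ccccc5)cc12 | intermediate
33 | 3,4-bis(benzyloxy)-1-[(1Z)-3-{2,4-bis(benzyloxy)-6-[(triisopropylsilyl)oxy]phenyl}prop-1-en-1-yl]-6-methoxy-8-[(2R,3R)-3,5,7-tris(benzyloxy)chroman-2-yl]-5H-benzo[7]annulen-5-one | CC(C)[Si](C(C)C)(C(C)C)Oc1cc(OCc5ccccc5)cc(OCc5ccccc5)c1C/C=C\c1cc(OCc5ccccc5)c(OCc5ccccc5)c2c(=O)c(OC)cc([C@H]3Oc4cc(OCc5ccccc5)cc(OCc5ccccc5)c4C[C@H]3OCc5ccccc5)cc12 | intermediate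
34 | 3,4-bis(benzyloxy)-1-[(2S,3R)-3-{2,4-bis(benzyloxy)-6-[(triisopropylsilyl)oxy]benzyl}oxiran-2-yl]-6-methoxy-8-[(2R,3R)-3,5,7-tris(benzyloxy)chroman-2-yl]-5H-benzo[7]annulen-5-one | CC(C)[Si](C(C)C)(C(C)C)Oc1cc(OCc5ccccc5)cc(OCc5ccccc5)c1C[C@H]8O[C@H]8c1cc(OCc5ccccc5)c(OCc5ccccc5)c2c(=O)c(OC)cc([C@H]3Oc4cc(OCc5ccccc5)cc(OCc5ccccc5)c4C[C@H]3OCc5ccccc5)cc12 | intermediate
35 | 3,4-bis(benzyloxy)-1-{(2S,3R)-3-[2,4-bis(benzyloxy)-6-hydroxybenzyl]oxiran-2-yl}-6-methoxy-8-[(2R,3R)-3,5,7-tris(benzyloxy)chroman-2-yl]-5H-benzo[7]annulen-5-one (not isolated) | Oc1cc(OCc5ccccc5)cc(OCc5ccccc5)c1C[C@H]8O[C@H]8c1cc(OCc5ccccc5)c(OCc5ccccc5)c2c(=O)c(OC)cc([C@H]3Oc4cc(OCc5ccccc5)cc(OCc5ccccc5)c4C[C@H]3OCc5ccccc5)cc12 | intermediate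
36 | 3,4-bis(benzyloxy)-1-[(2R,3R)-5,7-bis(benzyloxy)-3-hydroxychroman-2-yl]-6-methoxy-8-[(2R,3R)-3,5,7-tris(benzyloxy)chroman-2-yl]-5H-benzo[7]annulen-5-one | O[C@@H]1Cc2c(OCc5ccccc5)cc(OCc5ccccc5)cc2O[C@@H]1c1cc(OCc5ccccc5)c(OCc5ccccc5)c2c(=O)c(OC)cc([C@H]3Oc4cc(OCc5ccccc5)cc(OCc5ccccc5)c4C[C@H]3OCc5ccccc5)cc12 | intermediate
37 | 3,4,5-tris(benzyloxy)benzoic acid | OC(=O)c1cc(OCc2ccccc2)c(OCc2ccccc2)c(OCc2ccccc2)c1 | starting material
38 | (2R,3R)-5,7-bis(benzyloxy)-2-{3,4-bis(benzyloxy)-6-methoxy-5-oxo-8-[(2R,3R)-3,5,7-tris(benzyloxy)chroman-2-yl]-5H-benzo[7]annulen-1-yl}chroman-3-yl 3,4,5-tris(benzyloxy)benzoate | O=C(O[C@@H]1Cc2c(OCc5ccccc5)cc(OCc5ccccc5)cc2O[C@@H]1c1cc(OCc5ccccc5)c(OCc5ccccc5)c2c(=O)c(OC)cc([C@H]3Oc4cc(OCc5ccccc5)cc(OCc5ccccc5)c4C[C@H]3OCc5ccccc5)cc12)c1cc(OCc5ccccc5)c(OCc5ccccc5)c(OCc5ccccc5)c1 | intermediate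
39 | (2R,3R)-5,7-bis(benzyloxy)-2-{3,4-bis(benzyloxy)-6-hydroxy-5-oxo-8-[(2R,3R)-3,5,7-tris(benzyloxy)chroman-2-yl]-5H-benzo[7]annulen-1-yl}chroman-3-yl 3,4,5-tris(benzyloxy)benzoate | O=C(O[C@@H]1Cc2c(OCc5ccccc5)cc(OCc5ccccc5)cc2O[C@@H]1c1cc(OCc5ccccc5)c(OCc5ccccc5)c2c(=O)c(O)cc([C@H]3Oc4cc(OCc5ccccc5)cc(OCc5ccccc5)c4C[C@H]3OCc5ccccc5)cc12)c1cc(OCc5ccccc5)c(OCc5ccccc5)c(OCc5ccccc5)c1 | intermediate
40 | theaflavin-3-gallate | O=C(O[C@@H]1Cc2c(O)cc(O)cc2O[C@@H]1c1cc(O)c(O)c2c(=O)c(O)cc([C@H]3Oc4cc(O)cc(O)c4C[C@H]3O)cc12)c1cc(O)c(O)c(O)c1 | target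

## Step count and least certain steps

Total: 26 steps. Longest linear sequence: 20 steps (steps 1–9 and 16–26). The ring A fragment 25 takes 6 steps (10–15) and is used twice.

**Step 7 (key step).** The carbenoid may be intercepted by a ketal oxygen (oxonium ylide formation followed by a [2,3]-shift across the allylic system) or may add to a benzyl ring, which would divert material from cyclopropanation. In the acid stage the donor–acceptor bond C8–C9 may open instead of the fused bond, or adventitious water may hydrolyse the ketal. Fallback: set out from quinone 8 and use its enone reactivity instead of a carbenoid. The ylide from (2-tert-butoxy-2-oxoethyl)dimethylsulfonium bromide and DBU adds to C4 of 8, and the resulting enolate closes on the ylide carbon (Michael-initiated ring closure) to give tert-butyl 7-bromo-4,5-bis(benzyloxy)-2,3-dioxo-1a,2,3,7b-tetrahydro-1H-cyclopropa[a]naphthalene-1-carboxylate F1. Catalytic camphorsulfonic acid opens the fused bond of this cyclopropyl diketone to tert-butyl 1-bromo-3,4-bis(benzyloxy)-6-hydroxy-5-oxo-5H-benzo[7]annulene-8-carboxylate F2. Methylation with MeI and K2CO3 can only occur at O6, because an O5 ether would break the benzo aromaticity, and returns to 14. This bypasses steps 5 to 7.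

**Step 18.** The closure may lose regiocontrol (5-exo attack at C3 to a dihydrobenzofuran) or stereospecificity (ionisation at C2), because C2 is attached to the tropolone ring, whose basic carbonyl is protonated by the acid and then withdraws electrons. Fallback: set out from aldehyde 17 and form O1–C2 by an SN2 reaction at a carbon that cannot ionise, closing the ring at the unsubstituted carbon instead. Addition of CH2=CHMgBr at −78 °C gives racemic 1-bromo-3,4-bis(benzyloxy)-8-(1-hydroxyprop-2-en-1-yl)-6-methoxy-5H-benzo[7]annulen-5-one F3. Sharpless kinetic resolution (Ti(OiPr)4, L-(+)-diisopropyl tartrate, t-BuOOH) epoxidises the fast-reacting enantiomer to the erythro epoxy alcohol 1-bromo-3,4-bis(benzyloxy)-8-{(S)-hydroxy[(2R)-oxiran-2-yl]methyl}-6-methoxy-5H-benzo[7]annulen-5-one F4; being a resolution, this forfeits half of the material. Mitsunobu etherification with 3,5-bis(benzyloxy)phenol (PPh3, diisopropyl azodicarboxylate) inverts C2 and gives 1-bromo-3,4-bis(benzyloxy)-8-{(R)-[3,5-bis(benzyloxy)phenoxy][(2R)-oxiran-2-yl]methyl}-6-methoxy-5H-benzo[7]annulen-5-one F5. An intramolecular Friedel–Crafts epoxide–arene cyclisation (AuCl3/AgOTf catalysis) then attacks the terminal epoxide carbon 6-endo, breaks no bond to a stereocentre, and returns to 30.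

**Step 17 (and likewise step 22).** The stepwise collapse of the manganese–oxo adduct may leak to the trans-epoxide, and facial selectivity may be lower than for simple aryl alkenes because this alkene is conjugated with the electron-poor tropolone. Fallback: from 27 to 28 by a Shi-type epoxidation with a chiral dioxirane (the enantiomer of the glucose-derived oxazolidinone ketone that gives the (2S,3R)-epoxide, KHSO5), which transfers oxygen in a concerted way and cannot scramble alkene geometry. No new compound is made (F0).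

**Step 5.** Site selectivity between O1 and O2 may be poor, double methylation may occur, and the catechol may reoxidise in air. Fallback: a regiodefined Dakin-type sequence that sets out from naphthol 7. Ortho-formylation (MgCl2, Et3N, paraformaldehyde) gives 5-bromo-7,8-bis(benzyloxy)-1-hydroxynaphthalene-2-carbaldehyde F6. Methoxymethylation (MOMCl, iPr2NEt) gives 5-bromo-7,8-bis(benzyloxy)-1-(methoxymethoxy)naphthalene-2-carbaldehyde F7. Baeyer–Villiger oxidation with m-CPBA and methanolysis of the formate gives 5-bromo-7,8-bis(benzyloxy)-1-(methoxymethoxy)naphthalen-2-ol F8. Methylation (MeI, K2CO3) gives 5-bromo-7,8-bis(benzyloxy)-2-methoxy-1-(methoxymethoxy)naphthalene F9, and HCl in methanol removes the acetal and returns to 10.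

**Step 9.** The chloroenamine or the acid chloride may react at the basic tropone oxygen (chlorotropylium formation), and the tin hydride/palladium system may reduce the C1–Br bond. Fallback: from acid 15, thioesterification (EtSH, EDC, DMAP) gives S-ethyl 1-bromo-3,4-bis(benzyloxy)-6-methoxy-5-oxo-5H-benzo[7]annulene-8-carbothioate F10, and Fukuyama reduction (Et3SiH, Pd/C, acetone) returns to 17.

**Step 26.** Hydrogenation may go too far (saturation of the tropolone ring or hydrogenolysis of the benzylic C2–O1 bonds), and the chelating tropolone may poison the catalyst. Fallback: from 39 to 40 by Lewis-acid debenzylation with BCl3 and pentamethylbenzene as cation scavenger at −78 °C, which uses no hydrogen. No new compound is made (F0).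

## Further compounds

F1 | step 7 | tert-butyl 7-bromo-4,5-bis(benzyloxy)-2,3-dioxo-1a,2,3,7b-tetrahydro-1H-cyclopropa[a]naphthalene-1-carboxylate (racemic) | O=C1C2C(C(=O)OC(C)(C)C)C2c2c(Br)cc(OCc5ccccc5)c(OCc5ccccc5)c2C1=O
F2 | step 7 | tert-butyl 1-bromo-3,4-bis(benzyloxy)-6-hydroxy-5-oxo-5H-benzo[7]annulene-8-carboxylate | Brc1cc(OCc5ccccc5)c(OCc5ccccc5)c2c(=O)c(O)cc(C(=O)OC(C)(C)C)cc12
F3 | step 18 | 1-bromo-3,4-bis(benzyloxy)-8-(1-hydroxyprop-2-en-1-yl)-6-methoxy-5H-benzo[7]annulen-5-one (racemic) | Brc1cc(OCc5ccccc5)c(OCc5ccccc5)c2c(=O)c(OC)cc(C(O)C=C)cc12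
F4 | step 18 | 1-bromo-3,4-bis(benzyloxy)-8-{(S)-hydroxy[(2R)-oxiran-2-yl]methyl}-6-methoxy-5H-benzo[7]annulen-5-one | Brc1cc(OCc5ccccc5)c(OCc5ccccc5)c2c(=O)c(OC)cc([C@H](O)[C@H]4CO4)cc12
F5 | step 18 | 1-bromo-3,4-bis(benzyloxy)-8-{(R)-[3,5-bis(benzyloxy)phenoxy][(2R)-oxiran-2-yl]methyl}-6-methoxy-5H-benzo[7]annulen-5-one | Brc1cc(OCc5ccccc5)c(OCc5ccccc5)c2c(=O)c(OC)cc([C@@H](Oc3cc(OCc5ccccc5)cc(OCc5ccccc5)c3)[C@H]4CO4)cc12
F0 | step 17 | none | none
F6 | step 5 | 5-bromo-7,8-bis(benzyloxy)-1-hydroxynaphthalene-2-carbaldehyde | O=Cc1ccc2c(Br)cc(OCc3ccccc3)c(OCc3ccccc3)c2c1O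
F7 | step 5 | 5-bromo-7,8-bis(benzyloxy)-1-(methoxymethoxy)naphthalene-2-carbaldehyde | O=Cc1ccc2c(Br)cc(OCc3ccccc3)c(OCc3ccccc3)c2c1OCOC
F8 | step 5 | 5-bromo-7,8-bis(benzyloxy)-1-(methoxymethoxy)naphthalen-2-ol | Oc1ccc2c(Br)cc(OCc3ccccc3)c(OCc3ccccc3)c2c1OCOC
F9 | step 5 | 5-bromo-7,8-bis(benzyloxy)-2-methoxy-1-(methoxymethoxy)naphthalene | COc1ccc2c(Br)cc(OCc3ccccc3)c(OCc3ccccc3)c2c1OCOC
F10 | step 9 | S-ethyl 1-bromo-3,4-bis(benzyloxy)-6-methoxy-5-oxo-5H-benzo[7]annulene-8-carbothioate | Brc1cc(OCc5ccccc5)c(OCc5ccccc5)c2c(=O)c(OC)cc(C(=O)SCC)cc12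
F0 | step 26 | none | none
A1 | alternative 1 | 3,4,6-tris(benzyloxy)-1-[(2S,3R)-3-{2,4-bis(benzyloxy)-6-[(tert-butyldimethylsilyl)oxy]benzyl}oxiran-2-yl]-8-[(2S,3R)-3-{2,4-bis(benzyloxy)-6-(methoxymethoxy)benzyl}oxiran-2-yl]-5H-benzo[7]annulen-5-one | CC(C)(C)[Si](C)(C)Oc1cc(OCc5ccccc5)cc(OCc5ccccc5)c1C[C@H]6O[C@H]6c1cc(OCc5ccccc5)c(OCc5ccccc5)c2c(=O)c(OCc5ccccc5)cc([C@@H]7O[C@@H]7Cc3c(OCOC)cc(OCc5ccccc5)cc3OCc5ccccc5)cc12
A2 | alternative 1 | 3,4,6-tris(benzyloxy)-1-[(1Z)-3-{2,4-bis(benzyloxy)-6-[(tert-butyldimethylsilyl)oxy]phenyl}prop-1-en-1-yl]-8-[(1Z)-3-{2,4-bis(benzyloxy)-6-(methoxymethoxy)phenyl}prop-1-en-1-yl]-5H-benzo[7]annulen-5-one | CC(C)(C)[Si](C)(C)Oc1cc(OCc5ccccc5)cc(OCc5ccccc5)c1C/C=C\c1cc(OCc5ccccc5)c(OCc5ccccc5)c2c(=O)c(OCc5ccccc5)cc(/C=C\Cc3c(OCOC)cc(OCc5ccccc5)cc3OCc5ccccc5)cc12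
A3 | alternative 2 | bis(2-hydroxychroman) hemiketal: (2R,3R)-5,7-bis(benzyloxy)-2-hydroxy-2-{3,4,6-tris(benzyloxy)-5-oxo-8-[(2R,3R)-3,5,7-tris(benzyloxy)-2-hydroxychroman-2-yl]-5H-benzo[7]annulen-1-yl}chroman-3-yl 3,4,5-tris(benzyloxy)benzoate (one anomer drawn) | O=C(O[C@@H]1Cc2c(OCc5ccccc5)cc(OCc5ccccc5)cc2O[C@]1(O)c1cc(OCc5ccccc5)c(OCc5ccccc5)c2c(=O)c(OCc5ccccc5)cc([C@@]3(O)Oc4cc(OCc5ccccc5)cc(OCc5ccccc5)c4C[C@H]3OCc5ccccc5)cc12)c1cc(OCc5ccccc5)c(OCc5ccccc5)c(OCc5ccccc5)c1
A4 | alternative 2 | 3,5-bis(benzyloxy)-6-methylidenecyclohexa-2,4-dien-1-one (o-quinone methide) | C=C1C(=O)C=C(OCc2ccccc2)C=C1OCc1ccccc1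
A5 | alternative 2 | 2-{3,4,6-tris(benzyloxy)-8-[2-(benzyloxy)-1-(trimethylsilyloxy)ethenyl]-5-oxo-5H-benzo[7]annulen-1-yl}-2-(trimethylsilyloxy)ethenyl 3,4,5-tris(benzyloxy)benzoate (bis silyl enol ether, alkene geometry not specified) | C[Si](C)(C)OC(=COC(=O)c1cc(OCc5ccccc5)c(OCc5ccccc5)c(OCc5ccccc5)c1)c1cc(OCc5ccccc5)c(OCc5ccccc5)c2c(=O)c(OCc5ccccc5)cc(C(O[Si](C)(C)C)=COCc5ccccc5)cc12
A6 | alternative 3 | undeca-O-benzyl theaflavin-3-gallate | O=C(O[C@@H]1Cc2c(OCc5ccccc5)cc(OCc5ccccc5)cc2O[C@@H]1c1cc(OCc5ccccc5)c(OCc5ccccc5)c2c(=O)c(OCc5ccccc5)cc([C@H]3Oc4cc(OCc5ccccc5)cc(OCc5ccccc5)c4C[C@H]3OCc5ccccc5)cc12)c1cc(OCc5ccccc5)c(OCc5ccccc5)c(OCc5ccccc5)c1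
A7 | alternative 3 | 1-bromo-3,4,6-tris(benzyloxy)-8-iodo-5H-benzo[7]annulen-5-one | Brc1cc(OCc5ccccc5)c(OCc5ccccc5)c2c(=O)c(OCc5ccccc5)cc(I)cc12
A8 | alternative 3 | tributyl[(2R,3R)-3,5,7-tris(benzyloxy)chroman-2-yl]stannane (2,3-cis) | CCCC[Sn](CCCC)(CCCC)[C@H]3Oc4cc(OCc5ccccc5)cc(OCc5ccccc5)c4C[C@H]3OCc5ccccc5
A9 | alternative 3 | (2R,3R)-5,7-bis(benzyloxy)-2-(tributylstannyl)chroman-3-yl 3,4,5-tris(benzyloxy)benzoate (2,3-cis) | O=C(O[C@@H]1Cc2c(OCc5ccccc5)cc(OCc5ccccc5)cc2O[C@@H]1[Sn](CCCC)(CCCC)CCCC)c1cc(OCc5ccccc5)c(OCc5ccccc5)c(OCc5ccccc5)c1
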